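The cyclopentane ring is read as cyclopent-2-enone: the isopropenyl-bearing methine is the enone β-carbon, the adjacent methine carrying the linking CH2 is the α-carbon, and the methyl carbinol carbon is the carbonyl carbon. One rhodium/BINAP-catalysed operation adds the isopropenyl group of a 9-BBN borane to the enone and traps the resulting boron enolate with formaldehyde. This forms both exocyclic C–C bonds and both trans methine stereocentres; the precursors are the achiral enone, the alkenylborane and monomeric formaldehyde. The carbinol centre is then relayed from the CH2 arm, and the separately made dearomatised acylphloroglucinol ring is attached by reductive alkylation with the derived hydroxy aldehyde.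

Key step: step 2

Remark: the six-membered ring is a tautomeric enolised β-triketone; such compounds are drawn and named as the tautomer of the target SMILES, and the descriptor of the quaternary carbon refers to that tautomer.

Step 1
Reactants: 1 9-methoxy-9-borabicyclo[3.3.1]nonane (B-methoxy-9-BBN); 2 isopropenylmagnesium bromide
Product: 4 9-(prop-1-en-2-yl)-9-borabicyclo[3.3.1]nonane (B-isopropenyl-9-BBN), via methoxyborate complex 3 (not isolated)
Conditions: THF–pentane, −78 °C → rt; volatiles removed, pentane, filtration under argon, distillation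
Reagents that add atoms: none
Why: Alkylation of a borinic ester by a Grignard reagent: the alkenyl group adds to boron to give the methoxyborate, which sheds methoxymagnesium bromide as a precipitate once the medium is hydrocarbon-rich, leaving the free alkenylborane; no stereocentre is formed.

Step 2
Reactants: 4 B-isopropenyl-9-BBN; 5 cyclopent-2-en-1-one; 6 formaldehyde (monomer)
Product: 9 (2R,3R)-2-(hydroxymethyl)-3-(prop-1-en-2-yl)cyclopentan-1-one, via boron enolate 7 (not isolated), via borinate aldolate 8 (not isolated)
Conditions: [Rh(OMe)(cod)]2 (1.5 mol%), (R)-BINAP (3.3 mol%), toluene, 80 °C; then HCHO (gas from cracked paraformaldehyde), −78 → 0 °C; then pH 7 phosphate buffer, MeOH, 30% H2O2, 0 °C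
Reagents that add atoms: none
Why: Rhodium-catalysed asymmetric 1,4-addition with aldol trapping: the isopropenyl group passes from boron to the monovalent rhodium–BINAP methoxide, the alkenylrhodium species inserts enone 5 on the face chosen by the ligand, and the oxa-π-allylrhodium exchanges with a further molecule of 4 to release the 9-BBN enolate 7 and regenerate alkenylrhodium. The closest known reaction type is the rhodium/BINAP conjugate addition of B-aryl- and B-alkenyl-9-BBN reagents to cyclic enones followed by a boron aldol reaction, here with formaldehyde as the aldehyde. No ring is closed. The isopropenyl methine is set by (R)-BINAP, which on the established facial model for five- and six-membered enones should give the R centre; the α-methine is set by the substrate, since formaldehyde is delivered through a closed boron-bound transition state to the enolate face anti to the new isopropenyl group, and the trans isomer is also the thermodynamic one. The step needs transfer of the sp2 group only (the bicyclic alkyl arms of 9-BBN do not transmetalate), an enolate that stays at the former α-carbon (no proton source until work-up) and a single hydroxymethylation (aldolate 8 is a borinate, no longer an enolate); the buffered peroxide work-up at 0 °C should free the aldol without dehydration.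

Step 3
Reactants: 9 (2R,3R)-2-(hydroxymethyl)-3-(prop-1-en-2-yl)cyclopentan-1-one
Product: 10 (2R,3R)-2-{[(tert-butyldimethylsilyl)oxy]methyl}-3-(prop-1-en-2-yl)cyclopentan-1-one
Conditions: TBSCl, imidazole, DMF, 0 °C → rt
Reagents that add atoms: tert-butyldimethylsilyl chloride, CC(C)(C)[Si](C)(C)Cl
Why: Standard silylation of a primary alcohol, with imidazole too weak a base to cause retro-aldol cleavage or elimination of the β-hydroxy ketone; the bulky silyl ether also enlarges the steric bias of the CH2 arm for the next step.

Step 4
Reactants: 10 (2R,3R)-2-{[(tert-butyldimethylsilyl)oxy]methyl}-3-(prop-1-en-2-yl)cyclopentan-1-one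
Product: 11 (1R,2R,3R)-2-{[(tert-butyldimethylsilyl)oxy]methyl}-1-methyl-3-(prop-1-en-2-yl)cyclopentan-1-ol
Conditions: MeLi, CeCl3 (dried), THF, −78 °C; H2O work-up
Reagents that add atoms: methyllithium, C[Li] (transferred as MeCeCl2, C[Ce](Cl)Cl)
Why: Organocerium 1,2-addition to a ketone: the weakly basic MeCeCl2 should add without enolisation or β-elimination of the silyloxy group and attack the carbonyl face anti to the adjacent CH2OTBS arm, placing methyl trans and hydroxyl cis to that arm (1R), the more distant isopropenyl group on the other face being the weaker influence.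

Step 5
Reactants: 11 (1R,2R,3R)-2-{[(tert-butyldimethylsilyl)oxy]methyl}-1-methyl-3-(prop-1-en-2-yl)cyclopentan-1-ol
Product: 12 (1R,2R,3R)-2-(hydroxymethyl)-1-methyl-3-(prop-1-en-2-yl)cyclopentan-1-ol
Conditions: Bu4NF, THF, 0 °C → rt
Reagents that add atoms: none
Why: Fluoride cleavage of a primary silyl ether, which leaves the tertiary alcohol, the alkene and the three stereocentres untouched.

Step 6
Reactants: 12 (1R,2R,3R)-2-(hydroxymethyl)-1-methyl-3-(prop-1-en-2-yl)cyclopentan-1-ol
Product: 13 (1S,2R,5R)-2-hydroxy-2-methyl-5-(prop-1-en-2-yl)cyclopentane-1-carbaldehyde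
Conditions: TEMPO (10 mol%), PhI(OAc)2, CH2Cl2, rt; crude product used at once
Reagents that add atoms: none
Why: TEMPO/PhI(OAc)2 oxidation is selective for the primary alcohol of a primary/tertiary 1,3-diol and mild enough to spare the β-hydroxy aldehyde; the formyl-bearing centre is already in its more stable arrangement, trans to both neighbouring carbon substituents.

Step 7
Reactants: 14 2,4,6-trihydroxytoluene; 15 isobutyryl chloride
Product: 16 1-(2,4,6-trihydroxy-3-methylphenyl)-2-methylpropan-1-one
Conditions: AlCl3 (3.5 equiv), PhNO2, rt → 60 °C; ice/aq HCl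
Reagents that add atoms: none
Why: Friedel–Crafts acylation of a phloroglucinol: the two free ring positions of 14 are equivalent and the first acyl group deactivates the ring towards a second.

Step 8
Reactants: 16 1-(2,4,6-trihydroxy-3-methylphenyl)-2-methylpropan-1-one
Product: 17 (6R)-3,5-dihydroxy-6-methyl-6-(3-methylbut-2-en-1-yl)-2-(2-methylpropanoyl)cyclohexa-2,4-dien-1-one
Conditions: Pd2(dba)3·CHCl3 (2.5 mol%), trans-DACH-phenyl bis(2-diphenylphosphinobenzamide) ligand (7.5 mol%, whichever enantiomer leads to 6R), prenyl acetate (1.0 equiv), Et3N, CH2Cl2, 0 °C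
Reagents that add atoms: prenyl acetate (3-methylbut-2-en-1-yl acetate), CC(C)=CCOC(C)=O
Why: Proposed new method: zerovalent palladium ionises prenyl acetate to a cationic (1,1-dimethylallyl)palladium complex held in the chiral pocket of the diamide-bisphosphine ligand, and the triethylammonium phenoxide of 16 should attack its unsubstituted terminus through the methyl-bearing ring carbon, the most electron-rich carbon and the site favoured in base-mediated alkylations of such phenols, so that the ring is dearomatised and the quaternary centre is set by the catalyst, which distinguishes the two faces of the planar nucleophile (the ligand antipode that gives 6R is to be fixed in the first runs); O-prenyl ethers re-ionise under the conditions and funnel to carbon, and the weaker nucleophilicity of the more acidic product enolate should limit a second prenylation when the acetate is not used in excess; the closest known reaction types are the palladium-catalysed asymmetric allylic dearomatisation of naphthols with this ligand class, the ligand-controlled linear asymmetric prenylation of oxindoles, and the racemic dearomative prenylation of methylated acylphloroglucinols.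

Step 9
Reactants: 13 (1S,2R,5R)-2-hydroxy-2-methyl-5-(prop-1-en-2-yl)cyclopentane-1-carbaldehyde; 17 (6R)-3,5-dihydroxy-6-methyl-6-(3-methylbut-2-en-1-yl)-2-(2-methylpropanoyl)cyclohexa-2,4-dien-1-one
Product: 19 (6R)-3,5-dihydroxy-4-{[(1S,2R,5R)-2-hydroxy-2-methyl-5-(prop-1-en-2-yl)cyclopentyl]methyl}-6-methyl-6-(3-methylbut-2-en-1-yl)-2-(2-methylpropanoyl)cyclohexa-2,4-dien-1-one (target), via alkylidene triketone 18 (not isolated)
Conditions: L-proline (20 mol%), diethyl 2,6-dimethyl-1,4-dihydropyridine-3,5-dicarboxylate (Hantzsch ester, 1.2 equiv), CH2Cl2, rt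
Reagents that add atoms: none
Why: Three-component organocatalytic reductive alkylation of a cyclic 1,3-dicarbonyl C–H acid: proline-mediated Knoevenagel condensation of 13 at the only ring C–H of 17 should give alkylidene 18, which the Hantzsch ester reduces by conjugate hydride transfer; no stereocentre is created, and the neutral conditions should spare the tertiary alcohol, both alkenes and the quaternary centre.

Compound list
1 | 9-methoxy-9-borabicyclo[3.3.1]nonane (B-methoxy-9-BBN) | COB1C2CCCC1CCC2 | starting material
2 | isopropenylmagnesium bromide | C=C(C)[Mg]Br | starting material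
3 | methoxyborate complex, bromomagnesium 9-methoxy-9-(prop-1-en-2-yl)-9-boratabicyclo[3.3.1]nonane (formed in the flask) | CO[B-]1(C(C)=C)C2CCCC1CCC2.[Mg+]Br | intermediate
4 | 9-(prop-1-en-2-yl)-9-borabicyclo[3.3.1]nonane (B-isopropenyl-9-BBN) | C=C(C)B1C2CCCC1CCC2 | intermediate
5 | cyclopent-2-en-1-one | O=C1C=CCC1 | starting material
6 | formaldehyde (monomer from cracked paraformaldehyde) | C=O | starting material
7 | boron enolate, 9-{[(3R)-3-(prop-1-en-2-yl)cyclopent-1-en-1-yl]oxy}-9-borabicyclo[3.3.1]nonane (formed in the flask) | C=C(C)[C@@H]1CCC(OB2C3CCCC2CCC3)=C1 | intermediate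
8 | borinate aldolate, 9-{[(1R,5R)-2-oxo-5-(prop-1-en-2-yl)cyclopentyl]methoxy}-9-borabicyclo[3.3.1]nonane (formed in the flask) | C=C(C)[C@@H]1CCC(=O)[C@H]1COB2C3CCCC2CCC3 | intermediate
9 | (2R,3R)-2-(hydroxymethyl)-3-(prop-1-en-2-yl)cyclopentan-1-one (trans) | C=C(C)[C@@H]1CCC(=O)[C@H]1CO | intermediate
10 | (2R,3R)-2-{[(tert-butyldimethylsilyl)oxy]methyl}-3-(prop-1-en-2-yl)cyclopentan-1-one | C=C(C)[C@@H]1CCC(=O)[C@H]1CO[Si](C)(C)C(C)(C)C | intermediate
11 | (1R,2R,3R)-2-{[(tert-butyldimethylsilyl)oxy]methyl}-1-methyl-3-(prop-1-en-2-yl)cyclopentan-1-ol (OH cis to the CH2 arm) | C=C(C)[C@@H]1CC[C@@](C)(O)[C@H]1CO[Si](C)(C)C(C)(C)C | intermediate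
12 | (1R,2R,3R)-2-(hydroxymethyl)-1-methyl-3-(prop-1-en-2-yl)cyclopentan-1-ol | C=C(C)[C@@H]1CC[C@@](C)(O)[C@H]1CO | intermediate
13 | (1S,2R,5R)-2-hydroxy-2-methyl-5-(prop-1-en-2-yl)cyclopentane-1-carbaldehyde | C=C(C)[C@@H]1CC[C@@](C)(O)[C@H]1C=O | intermediate
14 | 2,4,6-trihydroxytoluene | Cc1c(O)cc(O)cc1O | starting material
15 | isobutyryl chloride | CC(C)C(Cl)=O | starting material
16 | 1-(2,4,6-trihydroxy-3-methylphenyl)-2-methylpropan-1-one | CC(C)C(=O)c1c(O)c(C)c(O)cc1O | intermediate
17 | (6R)-3,5-dihydroxy-6-methyl-6-(3-methylbut-2-en-1-yl)-2-(2-methylpropanoyl)cyclohexa-2,4-dien-1-one | CC(C)C(=O)C1=C(O)C=C(O)[C@@](C)(CC=C(C)C)C1=O | intermediate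
18 | alkylidene triketone, the Knoevenagel adduct of 13 at C4 of 17 (alkene geometry undefined; formed in the flask) | C=C(C)[C@@H]1CC[C@@](C)(O)[C@H]1C=C1C(=O)[C@@](C)(CC=C(C)C)C(=O)C(C(=O)C(C)C)=C1O | intermediate
19 | (6R)-3,5-dihydroxy-4-{[(1S,2R,5R)-2-hydroxy-2-methyl-5-(prop-1-en-2-yl)cyclopentyl]methyl}-6-methyl-6-(3-methylbut-2-en-1-yl)-2-(2-methylpropanoyl)cyclohexa-2,4-dien-1-one | C=C(C)[C@@H]1CC[C@@](C)(O)[C@H]1CC1=C(O)[C@@](C)(CC=C(C)C)C(=O)C(C(=O)C(C)C)=C1O | target

Total step count: 9. Longest linear sequence: 7 steps (steps 1 to 6, then step 9); steps 7 and 8 form the second branch.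

Steps most likely to fail

1. Step 8 (Proposed new method). The catalyst may discriminate the two faces of the phenoxide poorly, or the allyl complex may be attacked at its substituted terminus or by the unsubstituted ring carbon. In that case 16 would be prenylated without stereocontrol by the established base-mediated dearomative alkylation (NaOMe, prenyl bromide, MeOH, 0 °C). This should give the racemic dienone, racemic 3,5-dihydroxy-6-methyl-6-(3-methylbut-2-en-1-yl)-2-(2-methylpropanoyl)cyclohexa-2,4-dien-1-one F1, which would be resolved by preparative chromatography on a chiral stationary phase with an acidic modifier. The (6S)-enantiomer F2 is set aside, and the (6R)-enantiomer is 17, where the route is rejoined.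

2. Step 2. Capture of the boron enolate by gaseous formaldehyde may be incomplete or unclean, through oligomerisation of formaldehyde on the aldolate or dehydration of the aldol during work-up. The conjugate addition of 4 to 5 would then be run as before to boron enolate 7, which would be treated with n-BuLi and then Me3SiCl to give the isolable silyl enol ether, trimethyl{[(3R)-3-(prop-1-en-2-yl)cyclopent-1-en-1-yl]oxy}silane F3. A Mukaiyama-type hydroxymethylation of F3 with commercial aqueous formaldehyde and catalytic Yb(OTf)3 in THF–water, again anti to the isopropenyl group, should return the route at 9.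

3. Step 4. Facial selectivity of the methyl addition may be poor if the CH2OTBS arm does not dominate over the isopropenyl group. The carbinol would then be built by hydroxyl-directed oxygen delivery, setting out from 10:
- Wittig methylenation (Ph3PCH3Br, KN(SiMe3)2, THF) should give the exocyclic alkene, tert-butyldimethyl{[(1S,5R)-2-methylidene-5-(prop-1-en-2-yl)cyclopentyl]methoxy}silane F4.
- Bu4NF should free the homoallylic alcohol, [(1S,5R)-2-methylidene-5-(prop-1-en-2-yl)cyclopentyl]methanol F5.
- VO(acac)2/t-BuOOH epoxidation, directed by the CH2OH group to the face of the arm, should give the spiro-epoxide, [(3R,4R,5R)-5-(prop-1-en-2-yl)-1-oxaspiro[2.4]heptan-4-yl]methanol F6.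
- LiAlH4 opening at the epoxide CH2 should give diol 12, where the route is rejoined.

Further compounds
F1 | step 8 | racemic 3,5-dihydroxy-6-methyl-6-(3-methylbut-2-en-1-yl)-2-(2-methylpropanoyl)cyclohexa-2,4-dien-1-one | CC(C)C(=O)C1=C(O)C=C(O)C(C)(CC=C(C)C)C1=O
F2 | step 8 | (6S)-3,5-dihydroxy-6-methyl-6-(3-methylbut-2-en-1-yl)-2-(2-methylpropanoyl)cyclohexa-2,4-dien-1-one | CC(C)C(=O)C1=C(O)C=C(O)[C@](C)(CC=C(C)C)C1=O
F3 | step 2 | trimethyl{[(3R)-3-(prop-1-en-2-yl)cyclopent-1-en-1-yl]oxy}silane | C=C(C)[C@@H]1CCC(O[Si](C)(C)C)=C1
F4 | step 4 | tert-butyldimethyl{[(1S,5R)-2-methylidene-5-(prop-1-en-2-yl)cyclopentyl]methoxy}silane | C=C(C)[C@@H]1CCC(=C)[C@H]1CO[Si](C)(C)C(C)(C)C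
F5 | step 4 | [(1S,5R)-2-methylidene-5-(prop-1-en-2-yl)cyclopentyl]methanol | C=C(C)[C@@H]1CCC(=C)[C@H]1CO
F6 | step 4 | [(3R,4R,5R)-5-(prop-1-en-2-yl)-1-oxaspiro[2.4]heptan-4-yl]methanol | C=C(C)[C@@H]1CC[C@@]2(OC2)[C@H]1CO
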